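| setting | epsilon | gamma | alpha | eta | theta |
|---|---|---|---|---|---|
| J | 0.800 M | 0.480 M | 1.20 M | 0.800 M | 1.60 M |
| E | 0.640 M | 0.320 M | 0.640 M | 1.90 M | 1.30 M |
| time |  |  |  |  | 73 min |

| run | time / min | [X] / M |
|---|---|---|
| epsilon run | 2.6 | 0.0355 |
| epsilon run | 7.9 | 0.0900 |
| epsilon run | 15 | 0.1394 |
| epsilon run | 24 | 0.1768 |
| epsilon run | 34 | 0.1976 |
| epsilon run | 46 | 0.2167 |
| epsilon run | 59 | 0.2261 |
| epsilon run | 73 | 0.2324 |
| gamma run | 2.6 | 0.0152 |
| gamma run | 7.9 | 0.0434 |
| gamma run | 15 | 0.0668 |
| gamma run | 24 | 0.0880 |
| gamma run | 34 | 0.1003 |
| gamma run | 46 | 0.1106 |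
| gamma run | 59 | 0.1174 |
| gamma run | 73 | 0.1192 |
| alpha run | 2.6 | 0.0431 |
| alpha run | 7.9 | 0.1113 |
| alpha run | 15 | 0.1711 |
| alpha run | 24 | 0.2144 |
| alpha run | 34 | 0.2524 |
| alpha run | 46 | 0.2726 |
| alpha run | 59 | 0.2850 |
| alpha run | 73 | 0.2861 |
| eta run | 2.6 | 0.0564 |
| eta run | 7.9 | 0.1272 |
| eta run | 15 | 0.1811 |
| eta run | 24 | 0.2197 |
| eta run | 34 | 0.2472 |
| eta run | 46 | 0.2667 |
| eta run | 59 | 0.2766 |
| eta run | 73 | 0.2786 |

(readings scatter by 0.002 M)

- Overall: J + E -> X.
- Constant volume, constant temperature.
- Readings of a species count what is bound in complexes too.
- "The second partner" is E.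
- An order is taken over about fifteen percent of the charge, up and down.

- reaction order in [E] at the outset, round the charge of the epsilon run, defined at two percent of the J turned into X
- reaction order in [J] at the outset, round the charge of the epsilon run, defined at two percent of the J turned into X (one fixed amount of X, the same in the runs compared)
- X in the theta run at 73 min, as a share of the J charged

A flat X peak late in a run is easily read as a finished reaction, but in the epsilon run X levels near 0.2324 M, which is 36.3 % of the E charged, E being there the smaller charge and so the limiting reagent by the overall equation. The clock to count on this bench is the stall lifetime, meaning the last X reading divided by the rate read from the first point, 17.0 min in the epsilon run, as a reading with the scatter of that first point.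

The theta flask holds J and E at 1.60 M and 1.30 M, and its charge should stay untouched until sampled, because the lifetime moves with the charge: the gamma run reads 20.4 min, longer than the epsilon run. From gamma to epsilon, J rose 1.67-fold and E 2.00-fold, while the last X reading rose 1.95-fold. From epsilon to theta the factors on J and E are 2.00 and 2.03, so this note's own rough reckoning applies the gamma-to-epsilon ratios once more, although the factor on J is now larger than it was: a theta lifetime near 14.2 min and X near 0.453 M, or 28.3 % of the J charged. At 73 min the flask has passed 5.14 lifetimes, so on an exponential approach hardly any of that X is still to come.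

The forecast, reasoning that “This looks like a decaying active species or catalyst”, gives orders of 0.55 in E and 0.5 in J, and 22.5 %, which is lower than this note's figure.

    J + E → X (0.2202 /M/min)
    J + E → Z (0.1962 /M/min)
    J + E ⇌ JE, settled at all times (6.310 /M)
    2 E → Qi (0.3930 /M/min)

The theta run gives 31.4 % at 73 min, or 0.503 M of X, while the orders at the outset, round the charge of the epsilon run, are 0.73 in E and 0.60 in J. These steps fit the readings with a residual of 0.88 in units of the scatter, against 12 when the product reacts on with E instead. Spread over the reckoned lifetime of 14.2 min, that X corresponds to a first rate of 0.0354 M/min in the theta run. In the eta run the stall lifetime, taken from the last reading and the rate at the fixed amount of X, is 12.6 min, shorter than the 17.0 min of the epsilon run, and X in the eta run reaches a quarter of the J charged at 18.7 min, after 1.48 lifetimes.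

The readings stem from a simulated flask on assumed constants; scatter was added.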